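The route rests on reading the C3′ methyl of the O7 side chain as the CH2 of a terminal oxirane, which turns the vicinal C2′(OH)–C3′(OH)(CH3) pair into a 2-methylidene allylic carbinol. A titanium/D-(−)-diisopropyl tartrate/TBHP epoxidation run as a kinetic resolution converts only the (S)-carbinol, forms the C3′ oxirane and thereby fixes C2′ and C3′ in one operation; the coumarin bicycle (benzene ring fused to the pyran-2-one) takes no part and is attached last. The precursor is racemic 1-silyloxy-7-methyl-3-methylideneoct-6-en-2-ol, whose bulky, weakly coordinating TBDPS ether on O1′ is the only spectator group.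

Key step: step 3

Assumption: aldehyde 4 and isofraxidin 11 are taken as purchased; side-chain locants C1′–C7′ count from O7, and the C3′ methyl is the former oxirane CH2.

Remark on descriptors: C2′ is (S) in 6 and (R) from 7 on, and C3′ is (S) in 7 and (R) from 8 on, only because the CIP ranking changes; no bond at either centre is broken after step 3. The unreacted (R)-alcohol of step 3 is removed by chromatography.

Step 1
Reactants: 1 6-methylhept-5-en-2-one
Product: 3 6-methylhepta-1,5-dien-2-yl trifluoromethanesulfonate, via kinetic lithium enolate 2 (not isolated)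
Conditions: LDA (1.05 equiv), THF, −78 °C; then PhNTf2, −78 → 0 °C
Reagents that add atoms: N-phenylbis(trifluoromethanesulfonimide) (PhNTf2), O=S(=O)(N(c1ccccc1)S(=O)(=O)C(F)(F)F)C(F)(F)F
Why: Kinetic deprotonation of the methyl ketone by a hindered amide base at low temperature should give the less substituted enolate, which is O-sulfonylated to the terminal enol triflate (enol triflate formation); no stereocentre is involved.

Step 2
Reactants: 3 6-methylhepta-1,5-dien-2-yl trifluoromethanesulfonate; 4 (tert-butyldiphenylsilyloxy)acetaldehyde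
Product: 6 rac-1-(tert-butyldiphenylsilyloxy)-7-methyl-3-methylideneoct-6-en-2-ol, via alkenylchromium(III) dichloride 5 (not isolated)
Conditions: CrCl2 (4 equiv), NiCl2 (cat.), DMF, rt
Reagents that add atoms: none
Why: Nozaki–Hiyama–Kishi coupling, in which nickel inserts into the C–OTf bond, the alkenyl group passes to chromium(III) and adds only to the aldehyde carbonyl while the silyl ether and the trisubstituted olefin are tolerated; the carbinol C2′ forms without control, as wanted for the resolution.

Step 3
Reactants: 6 rac-1-(tert-butyldiphenylsilyloxy)-7-methyl-3-methylideneoct-6-en-2-ol (racemate; the (S)-enantiomer is the one epoxidised)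
Product: 7 (1R)-2-(tert-butyldiphenylsilyloxy)-1-[(2S)-2-(4-methylpent-3-en-1-yl)oxiran-2-yl]ethan-1-ol
Conditions: Ti(OiPr)4 (15 mol %), D-(−)-DIPT (20 mol %), anhydrous TBHP (0.45 equiv), 4 Å MS, CH2Cl2, −20 °C
Reagents that add atoms: tert-butyl hydroperoxide, CC(C)(C)OO
Why: The alkoxide of (S)-6 and the tert-butyl peroxide bind the same titanium of the tartrate-bridged dimer, and the peroxide oxygen passes in a concerted step to the C3′=CH2 π bond; the closest known reaction is the Sharpless kinetic resolution of 2-substituted secondary allylic alcohols. The oxirane (C3′, CH2, O) closes by direct [2+1] oxygen-atom transfer to the olefin, both C–O bonds forming together, so no separate ring-closing displacement occurs. C3′ is set by the ligand, D-(−)-DIPT delivering oxygen to the olefin face that makes the oxirane carbon (S). C2′ is selected, not created: only in the (S)-alcohol does CH2OTBDPS point away from the catalyst on that face, and A(1,2) strain against the C4′ chain reinforces the erythro outcome. The step needs enantiomer discrimination, face selection and chemoselectivity: the first two come from the tartrate and are protected by using less than half an equivalent of oxidant, the third from the requirement for a titanium-bound allylic hydroxyl, which the C6′=C7′ olefin lacks. The bulky silyl ether should keep O1′ off titanium, and catalytic titanium with sieves should limit opening of the 2,2-disubstituted oxirane.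

Step 4
Reactants: 7 (1R)-2-(tert-butyldiphenylsilyloxy)-1-[(2S)-2-(4-methylpent-3-en-1-yl)oxiran-2-yl]ethan-1-ol
Product: 8 (2R,3R)-1-(tert-butyldiphenylsilyloxy)-3,7-dimethyloct-6-ene-2,3-diol
Conditions: LiAlH4, THF, 0 °C → rt; Rochelle salt work-up
Reagents that add atoms: none
Why: Hydride reduction of an epoxide by SN2 attack at the unhindered oxirane CH2 (the quaternary carbon cannot be attacked) turns that CH2 into the C3′ methyl and leaves the C3′–O bond, and thus both stereocentres, untouched; the silyl ether and the isolated olefin are inert at this temperature.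

Step 5
Reactants: 8 (2R,3R)-1-(tert-butyldiphenylsilyloxy)-3,7-dimethyloct-6-ene-2,3-diol
Product: 9 (2R,3R)-3,7-dimethyloct-6-ene-1,2,3-triol
Conditions: TBAF, THF, 0 °C → rt
Reagents that add atoms: none
Why: Fluoride-mediated desilylation cleaves only the Si–O bond, so the primary hydroxyl is freed without any C–O bond being touched.

Step 6
Reactants: 9 (2R,3R)-3,7-dimethyloct-6-ene-1,2,3-triol
Product: 10 (2R,3R)-2,3-dihydroxy-3,7-dimethyloct-6-en-1-yl 4-methylbenzenesulfonate
Conditions: TsCl (1.05 equiv), Bu2SnO (2 mol %), Et3N, CH2Cl2, 0 °C → rt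
Reagents that add atoms: p-toluenesulfonyl chloride, Cc1ccc(cc1)S(=O)(=O)Cl
Why: Tin-acetal-mediated regioselective sulfonylation of a terminal 1,2-diol should place the tosyl group on the primary O1′ only, preparing C1′ for an SN2 etherification that cannot involve C2′ (a Mitsunobu activation of the free 1,2-diol could activate O2′ through a cyclic dioxaphosphorane); no stereocentre is touched.

Step 7
Reactants: 10 (2R,3R)-2,3-dihydroxy-3,7-dimethyloct-6-en-1-yl 4-methylbenzenesulfonate; 11 isofraxidin
Product: 12 target
Conditions: K2CO3, DMF, 60 °C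
Reagents that add atoms: none
Why: Williamson ether synthesis, in which the phenoxide of the acidic 7-hydroxycoumarin displaces the primary sulfonate at C1′ by SN2 without breaking any bond at C2′ or C3′; carbonate in dry DMF should leave the lactone and the tertiary alcohol alone.

Compound list
1 | 6-methylhept-5-en-2-one | CC(=O)CCC=C(C)C | starting material
2 | lithium 6-methylhepta-1,5-dien-2-olate (kinetic enolate) | [Li]OC(=C)CCC=C(C)C | intermediate
3 | 6-methylhepta-1,5-dien-2-yl trifluoromethanesulfonate | C=C(CCC=C(C)C)OS(=O)(=O)C(F)(F)F | intermediate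
4 | (tert-butyldiphenylsilyloxy)acetaldehyde | CC(C)(C)[Si](OCC=O)(c1ccccc1)c1ccccc1 | starting material
5 | (6-methylhepta-1,5-dien-2-yl)chromium(III) dichloride | C=C(CCC=C(C)C)[Cr](Cl)Cl | intermediate
6 | rac-1-(tert-butyldiphenylsilyloxy)-7-methyl-3-methylideneoct-6-en-2-ol (racemate; its (S)-enantiomer, drawn as F2 below, is the substrate consumed in step 3) | CC(C)(C)[Si](OCC(O)C(=C)CCC=C(C)C)(c1ccccc1)c1ccccc1 | intermediate
7 | (1R)-2-(tert-butyldiphenylsilyloxy)-1-[(2S)-2-(4-methylpent-3-en-1-yl)oxiran-2-yl]ethan-1-ol | CC(C)(C)[Si](OC[C@@H](O)[C@]1(CCC=C(C)C)CO1)(c1ccccc1)c1ccccc1 | intermediate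
8 | (2R,3R)-1-(tert-butyldiphenylsilyloxy)-3,7-dimethyloct-6-ene-2,3-diol | CC(C)(C)[Si](OC[C@@H](O)[C@](C)(O)CCC=C(C)C)(c1ccccc1)c1ccccc1 | intermediate
9 | (2R,3R)-3,7-dimethyloct-6-ene-1,2,3-triol | OC[C@@H](O)[C@](C)(O)CCC=C(C)C | intermediate
10 | (2R,3R)-2,3-dihydroxy-3,7-dimethyloct-6-en-1-yl 4-methylbenzenesulfonate | Cc1ccc(cc1)S(=O)(=O)OC[C@@H](O)[C@](C)(O)CCC=C(C)C | intermediate
11 | isofraxidin (7-hydroxy-6,8-dimethoxy-2H-chromen-2-one) | COc1cc2ccc(=O)oc2c(OC)c1O | starting material
12 | 7-{[(2R,3R)-2,3-dihydroxy-3,7-dimethyloct-6-en-1-yl]oxy}-6,8-dimethoxy-2H-chromen-2-one | COc1cc2ccc(=O)oc2c(OC)c1OC[C@@H](O)[C@](C)(O)CCC=C(C)C | target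

Total step count: 7. Longest linear sequence: 7 steps (1 → 3 → 6 → 7 → 8 → 9 → 10 → 12).

Steps most likely to fail

Step 3. The rate gap between the two enantiomers may be too small at the hindered 1,1-disubstituted olefin, so that the epoxy alcohol forms with eroded enantiomeric purity, or the titanium species may open the oxirane. The fallback sets out from 6 and comes back at 7. Compound 6 is oxidised with Dess–Martin periodinane to the enone 1-(tert-butyldiphenylsilyloxy)-7-methyl-3-methylideneoct-6-en-2-one F1. Corey–Bakshi–Shibata reduction with catecholborane should then give the single enantiomer (S)-1-(tert-butyldiphenylsilyloxy)-7-methyl-3-methylideneoct-6-en-2-ol F2; the (S)-oxazaborolidine is the choice if the branched alkenyl group acts as the large substituent. A hydroxyl-directed VO(acac)2/TBHP epoxidation, erythro-selective for 2-substituted allylic alcohols through A(1,2) strain, should give 7. The carbinol is then set by a reagent and C3′ by the substrate, with no resolution.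

Step 7. The C2′ hydroxyl may displace the sulfonate internally, and the resulting oxirane may migrate along the chain (Payne-type equilibration) faster than the hindered phenoxide attacks C1′, leading to slow conversion or regioisomeric ethers. The fallback sets out from 8 and comes back at 12. The 2′,3′-diol of 8 is tied up with 2,2-dimethoxypropane/PPTS as the acetonide tert-butyl{[(4R,5R)-2,2,5-trimethyl-5-(4-methylpent-3-en-1-yl)-1,3-dioxolan-4-yl]methoxy}diphenylsilane F3. TBAF frees the primary alcohol [(4R,5R)-2,2,5-trimethyl-5-(4-methylpent-3-en-1-yl)-1,3-dioxolan-4-yl]methanol F4. A Mitsunobu reaction (PPh3, DIAD) with 11, now without a free vicinal hydroxyl, should give the aryl ether 6,8-dimethoxy-7-{[(4R,5R)-2,2,5-trimethyl-5-(4-methylpent-3-en-1-yl)-1,3-dioxolan-4-yl]methoxy}-2H-chromen-2-one F5. Aqueous acetic acid then removes the acetonide to give 12.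

Step 1. Equilibration of the enolate before or during O-sulfonylation would erode the terminal/internal regiocontrol and carry isomeric triflates into the coupling. The fallback sets out from 1 and comes back at 6. Ketone 1 is condensed with 2,4,6-triisopropylbenzenesulfonyl hydrazide to 6-methylhept-5-en-2-one 2,4,6-triisopropylbenzenesulfonylhydrazone F6. Two equivalents of n-BuLi (THF/TMEDA, −78 → 0 °C) trigger a Shapiro reaction on the methyl side to give (6-methylhepta-1,5-dien-2-yl)lithium F7. This is added at −78 °C to aldehyde 4 to give 6 directly, by-passing 3 and the chromium coupling.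

Further compounds
F1 | step 3 | 1-(tert-butyldiphenylsilyloxy)-7-methyl-3-methylideneoct-6-en-2-one | CC(C)(C)[Si](OCC(=O)C(=C)CCC=C(C)C)(c1ccccc1)c1ccccc1
F2 | step 3 | (S)-1-(tert-butyldiphenylsilyloxy)-7-methyl-3-methylideneoct-6-en-2-ol | CC(C)(C)[Si](OC[C@@H](O)C(=C)CCC=C(C)C)(c1ccccc1)c1ccccc1
F3 | step 7 | tert-butyl{[(4R,5R)-2,2,5-trimethyl-5-(4-methylpent-3-en-1-yl)-1,3-dioxolan-4-yl]methoxy}diphenylsilane | CC(C)(C)[Si](OC[C@H]1OC(C)(C)O[C@]1(C)CCC=C(C)C)(c1ccccc1)c1ccccc1
F4 | step 7 | [(4R,5R)-2,2,5-trimethyl-5-(4-methylpent-3-en-1-yl)-1,3-dioxolan-4-yl]methanol | OC[C@H]1OC(C)(C)O[C@]1(C)CCC=C(C)C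
F5 | step 7 | 6,8-dimethoxy-7-{[(4R,5R)-2,2,5-trimethyl-5-(4-methylpent-3-en-1-yl)-1,3-dioxolan-4-yl]methoxy}-2H-chromen-2-one | COc1cc2ccc(=O)oc2c(OC)c1OC[C@H]1OC(C)(C)O[C@]1(C)CCC=C(C)C
F6 | step 1 | 6-methylhept-5-en-2-one 2,4,6-triisopropylbenzenesulfonylhydrazone | CC(CCC=C(C)C)=NNS(=O)(=O)c1c(C(C)C)cc(C(C)C)cc1C(C)C
F7 | step 1 | (6-methylhepta-1,5-dien-2-yl)lithium | [Li]C(=C)CCC=C(C)C
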